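## Plan

- **Cuts:** O–CHO at C15, C8=C17 (Wittig), C4–C18 (enolate methylation) and C2–C3 (carbonyl-ene, opens ring A). C9–C11 and C1–C10 are then cut together, and re-forming a C4–C7 bond turns the remainder into a pinane.
- **Enabling feature:** ring B (C5–C10), with C20 on quaternary C10 and with C4 on C5 carrying two one-carbon branches (later C3 and C19), is atom for atom the ten-carbon skeleton of verbenone. C8 is the carbonyl, C9=C10 the enone, and C4 the CMe2 bridge tied to C5 and C7.
- **Forward order:** the C11–C16 chain (as a triflate) and a vinyl group (C1–C2) are joined to verbenone in one operation. The cyclobutane bond C4–C7 is then broken, freeing ring B with an isopropenyl group on C5, and ring A closes last (C2–C3).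
- **End game:** C2 deoxygenation, oxidation of C19, C17 by Wittig, C18 by methylation, then the formate.
- **Stereochemistry:** C5 comes from (+)-verbenone and C13 from the (R)-3-methylglutaric half ester. C10 is set by attack anti to the CMe2 bridge, C9 by equilibration next to the C8 ketone, and C4 by methylation opposite the axial C20.

Key step: step 5

Assumption: labdane numbering is used for all intermediates; centres that are created and erased again (C2–OH, C8–OH, C4–H) should form as epimer mixtures and carry no configuration in the SMILES.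

## Route

Step 1
Reactants: 1 methyl hydrogen (R)-3-methylglutarate
Product: 2 methyl (R)-5-hydroxy-3-methylpentanoate
Conditions: BH3·SMe2 (1.1 equiv), THF, 0 °C → rt; H2O quench
Reagents that add atoms: none
Why: Borane reduces the free carboxylic acid far faster than the methyl ester (chemoselective acid reduction), C13 is untouched, and crude 2 is used at once so that it does not lactonise.

Step 2
Reactants: 2 methyl (R)-5-hydroxy-3-methylpentanoate
Product: 3 methyl (R)-3-methyl-5-(pivaloyloxy)pentanoate
Conditions: tBuCOCl, pyridine, DMAP (cat.), CH2Cl2, 0 °C → rt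
Reagents that add atoms: pivaloyl chloride, CC(C)(C)C(=O)Cl
Why: DMAP-catalysed acylation of a primary alcohol; the pivalate is chosen because it withstands the Lewis acid/Ac2O medium of step 7 and, being a poor nucleophile, cannot close a tetrahydropyran onto the later triflate carbon.

Step 3
Reactants: 3 methyl (R)-3-methyl-5-(pivaloyloxy)pentanoate
Product: 4 (S)-5-hydroxy-3-methylpentyl pivalate
Conditions: LiBH4, MeOH (1 equiv), Et2O, 0 °C → rt
Reagents that add atoms: none
Why: LiBH4 reduces the unhindered methyl ester while the tert-alkyl carboxylate is sterically shielded (chemoselective ester reduction), and acyl migration across eight atoms, which would erode the purity at C13, is not expected.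

Step 4
Reactants: 4 (S)-5-hydroxy-3-methylpentyl pivalate
Product: 5 (R)-3-methyl-5-(trifluoromethylsulfonyloxy)pentyl pivalate
Conditions: Tf2O, 2,6-lutidine, CH2Cl2, −78 °C
Reagents that add atoms: trifluoromethanesulfonic anhydride, O=S(=O)(OS(=O)(=O)C(F)(F)F)C(F)(F)F
Why: Sulfonylation of a primary alcohol with Tf2O and a hindered pyridine base at low temperature gives the alkyl triflate, which is filtered through silica and used the same day.

Step 5
Reactants: 6 (1R,5R)-(+)-verbenone; 7 vinylmagnesium bromide; 5 (R)-3-methyl-5-(trifluoromethylsulfonyloxy)pentyl pivalate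
Product: 10 (3S)-5-[(1R,3S,4S,5S)-4-ethenyl-4,6,6-trimethyl-2-oxobicyclo[3.1.1]heptan-3-yl]-3-methylpentyl pivalate (vinyl on C10 plus chain on C9 both anti to the CMe2 bridge; 9-epi series), via trimethylsilyl enol ether 8 (not isolated), via lithium enolate 9 (not isolated)
Conditions: 7, CuBr·SMe2 (10 mol %), Me3SiCl, THF, −78 → −30 °C; volatiles off, dry pentane, filtration under Ar, solvent switch to THF; MeLi (halide-free, 1.0 equiv), 0 °C; 5, −78 → −20 °C
Reagents that add atoms: chlorotrimethylsilane, C[Si](C)(C)Cl (silyl group of 8 only); methyllithium, [Li]C (lithium of 9 only)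
Why: CuBr·SMe2 and 7 give a vinylcopper reagent that complexes the enone of 6 on the face turned toward the CH2 bridge and transfers vinyl to C10 (bond C1–C10), Me3SiCl trapping the enolate as 8 and keeping 1,2-addition down; after the magnesium and copper salts are removed, halide-free MeLi cleaves the O–Si bond to the lithium enolate 9, which displaces triflate from 5 by SN2 attack through C9 (bond C9–C11). The closest known reaction type is the three-component coupling of an enone by copper-mediated conjugate addition and enolate alkylation, which is established for verbenone. No ring is closed. C10 is controlled by the gem-dimethyl bridge, which covers the β face, so that vinyl becomes α and trans to C4 as the later trans-decalin demands; the same bridge sends the chain to the α face of C9, giving the unnatural epimer that step 8 corrects. The step needs regiocontrol of enolisation and mono-alkylation, both secured by the substrate because C7 is a bridgehead that cannot enolise and C9 is flanked by quaternary C10. It also needs C- over O-alkylation and a long-lived electrophile, which the lithium counter-ion in THF without dipolar cosolvent, the absence of halide (no triflate-to-bromide exchange) and the non-nucleophilic pivalate of 5 (no cyclisation onto the triflate carbon) should provide.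

Step 6
Reactants: 10 the 9-alkyl-10-vinyl pinanone
Product: 12 (3S)-5-[(1R,3S,4S,5S)-4-(2-hydroxyethyl)-4,6,6-trimethyl-2-oxobicyclo[3.1.1]heptan-3-yl]-3-methylpentyl pivalate, via B-alkyl catecholborane 11 (not isolated)
Conditions: catecholborane, RhCl(PPh3)3 (2 mol %), THF, rt; then H2O2, aq. NaOH, 0 °C
Reagents that add atoms: catecholborane, [H]B1Oc2ccccc2O1 (boryl group of 11 only); hydrogen peroxide, OO
Why: Rhodium-catalysed hydroboration directs catecholborane to the C=C bond in preference to the hindered C8 ketone and places boron on terminal C2, and alkaline peroxide then replaces boron by hydroxyl.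

Step 7
Reactants: 12 the 10-(2-hydroxyethyl) pinanone
Product: 14 (4S,5S,6S)-5-(2-acetoxyethyl)-5-methyl-6-[(3S)-3-methyl-5-(pivaloyloxy)pentyl]-4-(prop-1-en-2-yl)cyclohex-1-en-1-yl acetate (C7=C8 enol acetate; 9-epi series), via primary acetate 13 (not isolated)
Conditions: BF3·OEt2, Zn(OAc)2, Ac2O, 0 °C → rt
Reagents that add atoms: acetic anhydride, CC(=O)OC(C)=O
Why: The primary alcohol is acetylated at once, then BF3 bound to the C8 carbonyl triggers strain-releasing heterolysis of the cyclobutane bond C4–C7 (the known Lewis-acid cleavage of pinan-2-ones in Ac2O), the enolate is trapped as the C7=C8 enol acetate and the tertiary C4 cation loses a methyl proton to give the isopropenyl group, with C5, C9 and C10 untouched.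

Step 8
Reactants: 14 the enol acetate
Product: 15 (3S)-5-[(1R,2S,3S)-2-(2-hydroxyethyl)-2-methyl-6-oxo-3-(prop-1-en-2-yl)cyclohexyl]-3-methylpentyl pivalate (chain on C9 now equatorial; H-9 α)
Conditions: K2CO3, MeOH, rt, until the C9 equilibrium is reached
Reagents that add atoms: none
Why: Methanolysis removes the enol acetate and the primary acetate but not the pivalate, and the freed ketone epimerises through its enolate to the more stable C9 epimer, in which the side chain, the C1 chain and the isopropenyl group are all equatorial (natural configuration).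

Step 9
Reactants: 15 the hydroxy ketone
Product: 16 (3S)-3-methyl-5-[(1R,2S,3S)-2-methyl-6-oxo-2-(2-oxoethyl)-3-(prop-1-en-2-yl)cyclohexyl]pentyl pivalate
Conditions: Dess–Martin periodinane, CH2Cl2, rt
Reagents that add atoms: none
Why: Dess–Martin oxidation converts the primary alcohol into the C2 aldehyde under mild conditions that leave alkene, ketone, ester and C9 alone.

Step 10
Reactants: 16 the keto aldehyde
Product: 17 2ξ-hydroxy-15-(pivaloyloxy)-17,18-dinorlabd-4(19)-en-8-one (trans-decalin; 5α-H, 9α-H, 10β-methyl, 13S)
Conditions: Me2AlCl (3 equiv), CH2Cl2, −78 → −20 °C; H2O quench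
Reagents that add atoms: none
Why: In this intramolecular carbonyl-ene reaction of type 2 (ene unit tethered through its central carbon) the isopropenyl CH2 (C3) attacks the Me2AlCl-activated aldehyde C2 through a chair-like array with both tethers equatorial on ring B and a methyl hydrogen passes to oxygen, so ring A closes as a trans-decalin fixed by C5 and C10 with an exocyclic C4=CH2, the C2 carbinol centre (axial expected) is removed in step 12, and the less electrophilic and remote C8 ketone stays out.

Step 11
Reactants: 17 the homoallylic alcohol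
Product: 18 2-O-(imidazol-1-ylthiocarbonyl) derivative of 17
Conditions: (imidazol-1-yl)2C=S, DMAP (cat.), ClCH2CH2Cl, 70 °C
Reagents that add atoms: 1,1'-thiocarbonyldiimidazole, S=C(n1ccnc1)n1ccnc1
Why: Thioacylation of the secondary alcohol under neutral conditions gives the Barton–McCombie precursor and avoids the enolate chemistry at the ketone that a strong-base xanthate protocol would risk.

Step 12
Reactants: 18 the thiocarbonyl derivative
Product: 19 15-(pivaloyloxy)-17,18-dinorlabd-4(19)-en-8-one
Conditions: nBu3SnH, AIBN (cat.), toluene, 100 °C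
Reagents that add atoms: none
Why: In this Barton–McCombie deoxygenation the stannyl radical adds to C=S, the C2 radical is released, and it is quenched by concentrated nBu3SnH faster than it can attack the homoallylic alkene.

Step 13
Reactants: 19 the methylene ketone
Product: 21 15-(pivaloyloxy)-17,18-dinorlabdane-8ξ,19-diol (4ξ), via bis-boron adduct 20 (not isolated)
Conditions: BH3·THF (excess), THF, 0 °C → rt; then H2O2, aq. NaOH
Reagents that add atoms: borane–tetrahydrofuran, B.C1CCOC1 (boron of 20 only); hydrogen peroxide, OO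
Why: Anti-Markovnikov hydroboration–oxidation puts oxygen on the CH2 terminus (C19) of the exocyclic alkene while borane also reduces the C8 ketone, and the new C4–H and C8–OH centres (attack from the α face opposite C20 expected) are erased in steps 17 and 14.

Step 14
Reactants: 21 the diol
Product: 22 8-oxo-15-(pivaloyloxy)-17,18-dinorlabdan-19-oic acid (4ξ)
Conditions: CrO3, H2SO4, H2O, acetone, 0 °C
Reagents that add atoms: water (of the aqueous oxidant), O
Why: Jones oxidation takes the primary alcohol through the aldehyde hydrate to the C19 acid and the secondary alcohol back to the C8 ketone in one operation, the pivalate being acid-stable and no alkene being present.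

Step 15
Reactants: 22 the keto acid
Product: 23 2-(trimethylsilyl)ethyl 8-oxo-15-(pivaloyloxy)-17,18-dinorlabdan-19-oate (4ξ)
Conditions: Me3SiCH2CH2OH, EDC·HCl, DMAP, CH2Cl2, rt
Reagents that add atoms: 2-(trimethylsilyl)ethanol, C[Si](C)(C)CCO
Why: Steglich-type carbodiimide esterification of the still secondary (C4–H) acid installs an ester that, once quaternary and axial and thus closed to saponification, can be cleaved by fluoride at silicon.

Step 16
Reactants: 23 the keto ester
Product: 24 2-(trimethylsilyl)ethyl 15-(pivaloyloxy)-18-norlabd-8(17)-en-19-oate (4ξ)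
Conditions: Ph3PCH3Br, KOtBu, THF, rt → 50 °C
Reagents that add atoms: methyltriphenylphosphonium bromide, C[P+](c1ccccc1)(c1ccccc1)c1ccccc1.[Br-]
Why: Wittig methylenation of 8-oxo-17-norlabdanes is well known, the esters are inert to the non-stabilised ylide, and its basicity keeps C9 in equilibrium so that the equatorial epimer with the more open carbonyl is drained to product.

Step 17
Reactants: 24 the C4–H ester
Product: 26 2-(trimethylsilyl)ethyl 15-(pivaloyloxy)labd-8(17)-en-19-oate (4S), via lithium ester enolate 25 (not isolated)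
Conditions: LiN(iPr)2, THF, −78 → 0 °C; MeI, DMPU, −78 °C → rt
Reagents that add atoms: lithium diisopropylamide, CC(C)N([Li])C(C)C (lithium of 25 only); iodomethane, CI
Why: In this ester enolate alkylation the exocyclic C4 enolate is shielded on its β face by the axial C20 methyl, so MeI enters from the α (equatorial) side and gives the equatorial C18 methyl and the axial C19 ester, the outcome established for C4 esters of trans-decalins with a C10 methyl.

Step 18
Reactants: 26 the diester
Product: 27 2-(trimethylsilyl)ethyl 15-hydroxylabd-8(17)-en-19-oate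
Conditions: NaOMe (cat.), MeOH, 50 °C
Reagents that add atoms: none
Why: Methoxide transesterification removes the primary pivalate, whereas the quaternary axial C19 ester is closed to acyl attack.

Step 19
Reactants: 27 the hydroxy ester
Product: 28 15-hydroxylabd-8(17)-en-19-oic acid (imbricatolic acid)
Conditions: nBu4NF, THF, rt; dilute HCl to pH 4
Reagents that add atoms: none
Why: Fluoride attacks silicon and the ester fragments to carboxylate, ethene and Me3SiF, so the hindered carbonyl need not be attacked and the exocyclic alkene sees neither strong acid nor strong base.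

Step 20
Reactants: 28 the hydroxy acid
Product: 29 15-formyloxylabd-8(17)-en-19-oic acid (target)
Conditions: HCO2Ac (freshly prepared), pyridine, CH2Cl2, 0 °C
Reagents that add atoms: acetic formic anhydride, CC(=O)OC=O
Why: Acetic formic anhydride transfers its more electrophilic formyl group to the primary alcohol, and any mixed anhydride at the hindered C19 acid is hydrolysed on aqueous work-up.

## Compound list

1 | methyl hydrogen (R)-3-methylglutarate | COC(=O)C[C@H](C)CC(=O)O | starting material
2 | methyl (R)-5-hydroxy-3-methylpentanoate | COC(=O)C[C@H](C)CCO | intermediate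
3 | methyl (R)-3-methyl-5-(pivaloyloxy)pentanoate | COC(=O)C[C@H](C)CCOC(=O)C(C)(C)C | intermediate
4 | (S)-5-hydroxy-3-methylpentyl pivalate | OCC[C@H](C)CCOC(=O)C(C)(C)C | intermediate
5 | (R)-3-methyl-5-(trifluoromethylsulfonyloxy)pentyl pivalate | O=S(=O)(OCC[C@H](C)CCOC(=O)C(C)(C)C)C(F)(F)F | intermediate
6 | (1R,5R)-(+)-verbenone | O=C1C=C(C)[C@H]2C[C@@H]1C2(C)C | starting material
7 | vinylmagnesium bromide | C=C[Mg]Br | starting material
8 | [(1R,4S,5S)-4-ethenyl-4,6,6-trimethylbicyclo[3.1.1]hept-2-en-2-yl]oxytrimethylsilane | C[Si](C)(C)OC1=C[C@@](C)(C=C)[C@H]2C[C@@H]1C2(C)C | intermediate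
9 | lithium enolate corresponding to 8 | [Li]OC1=C[C@@](C)(C=C)[C@H]2C[C@@H]1C2(C)C | intermediate
10 | (3S)-5-[(1R,3S,4S,5S)-4-ethenyl-4,6,6-trimethyl-2-oxobicyclo[3.1.1]heptan-3-yl]-3-methylpentyl pivalate | O=C1[C@@H](CC[C@H](C)CCOC(=O)C(C)(C)C)[C@@](C)(C=C)[C@H]2C[C@@H]1C2(C)C | intermediate
11 | B-alkyl catecholborane from 10 (boron on C2) | O=C1[C@@H](CC[C@H](C)CCOC(=O)C(C)(C)C)[C@@](C)(CCB3Oc4ccccc4O3)[C@H]2C[C@@H]1C2(C)C | intermediate
12 | (3S)-5-[(1R,3S,4S,5S)-4-(2-hydroxyethyl)-4,6,6-trimethyl-2-oxobicyclo[3.1.1]heptan-3-yl]-3-methylpentyl pivalate | O=C1[C@@H](CC[C@H](C)CCOC(=O)C(C)(C)C)[C@@](C)(CCO)[C@H]2C[C@@H]1C2(C)C | intermediate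
13 | primary (C2) acetate of 12 | O=C1[C@@H](CC[C@H](C)CCOC(=O)C(C)(C)C)[C@@](C)(CCOC(C)=O)[C@H]2C[C@@H]1C2(C)C | intermediate
14 | (4S,5S,6S)-5-(2-acetoxyethyl)-5-methyl-6-[(3S)-3-methyl-5-(pivaloyloxy)pentyl]-4-(prop-1-en-2-yl)cyclohex-1-en-1-yl acetate | CC(=O)OC1=CC[C@@H](C(C)=C)[C@](C)(CCOC(C)=O)[C@@H]1CC[C@H](C)CCOC(=O)C(C)(C)C | intermediate
15 | (3S)-5-[(1R,2S,3S)-2-(2-hydroxyethyl)-2-methyl-6-oxo-3-(prop-1-en-2-yl)cyclohexyl]-3-methylpentyl pivalate | O=C1CC[C@@H](C(C)=C)[C@](C)(CCO)[C@H]1CC[C@H](C)CCOC(=O)C(C)(C)C | intermediate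
16 | (3S)-3-methyl-5-[(1R,2S,3S)-2-methyl-6-oxo-2-(2-oxoethyl)-3-(prop-1-en-2-yl)cyclohexyl]pentyl pivalate | O=C1CC[C@@H](C(C)=C)[C@](C)(CC=O)[C@H]1CC[C@H](C)CCOC(=O)C(C)(C)C | intermediate
17 | 2ξ-hydroxy-15-(pivaloyloxy)-17,18-dinorlabd-4(19)-en-8-one | O=C1CC[C@@H]2[C@](C)(CC(O)CC2=C)[C@H]1CC[C@H](C)CCOC(=O)C(C)(C)C | intermediate
18 | 2-O-(imidazol-1-ylthiocarbonyl) derivative of 17 | O=C1CC[C@@H]2[C@](C)(CC(OC(=S)n3ccnc3)CC2=C)[C@H]1CC[C@H](C)CCOC(=O)C(C)(C)C | intermediate
19 | 15-(pivaloyloxy)-17,18-dinorlabd-4(19)-en-8-one | O=C1CC[C@@H]2[C@](C)(CCCC2=C)[C@H]1CC[C@H](C)CCOC(=O)C(C)(C)C | intermediate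
20 | bis-boron adduct of 19 (C19–BH2 and C8–O–BH2, drawn in its simplest form) | BOC1CC[C@@H]2[C@](C)(CCCC2CB)[C@H]1CC[C@H](C)CCOC(=O)C(C)(C)C | intermediate
21 | 15-(pivaloyloxy)-17,18-dinorlabdane-8ξ,19-diol (4ξ) | OC1CC[C@@H]2[C@](C)(CCCC2CO)[C@H]1CC[C@H](C)CCOC(=O)C(C)(C)C | intermediate
22 | 8-oxo-15-(pivaloyloxy)-17,18-dinorlabdan-19-oic acid (4ξ) | O=C1CC[C@@H]2[C@](C)(CCCC2C(=O)O)[C@H]1CC[C@H](C)CCOC(=O)C(C)(C)C | intermediate
23 | 2-(trimethylsilyl)ethyl 8-oxo-15-(pivaloyloxy)-17,18-dinorlabdan-19-oate (4ξ) | O=C1CC[C@@H]2[C@](C)(CCCC2C(=O)OCC[Si](C)(C)C)[C@H]1CC[C@H](C)CCOC(=O)C(C)(C)C | intermediate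
24 | 2-(trimethylsilyl)ethyl 15-(pivaloyloxy)-18-norlabd-8(17)-en-19-oate (4ξ) | C=C1CC[C@@H]2[C@](C)(CCCC2C(=O)OCC[Si](C)(C)C)[C@H]1CC[C@H](C)CCOC(=O)C(C)(C)C | intermediate
25 | lithium enolate of 24 (C4=C19) | C=C1CC[C@@H]2[C@](C)(CCCC2=C(O[Li])OCC[Si](C)(C)C)[C@H]1CC[C@H](C)CCOC(=O)C(C)(C)C | intermediate
26 | 2-(trimethylsilyl)ethyl 15-(pivaloyloxy)labd-8(17)-en-19-oate | C=C1CC[C@@H]2[C@](C)(CCC[C@]2(C)C(=O)OCC[Si](C)(C)C)[C@H]1CC[C@H](C)CCOC(=O)C(C)(C)C | intermediate
27 | 2-(trimethylsilyl)ethyl 15-hydroxylabd-8(17)-en-19-oate | C=C1CC[C@@H]2[C@](C)(CCC[C@]2(C)C(=O)OCC[Si](C)(C)C)[C@H]1CC[C@H](C)CCO | intermediate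
28 | 15-hydroxylabd-8(17)-en-19-oic acid (imbricatolic acid) | C=C1CC[C@@H]2[C@](C)(CCC[C@]2(C)C(=O)O)[C@H]1CC[C@H](C)CCO | intermediate
29 | 15-formyloxylabd-8(17)-en-19-oic acid, (4S,5R,9S,10R,13S) | C=C1CC[C@@H]2[C@](C)(CCC[C@]2(C)C(=O)O)[C@H]1CC[C@H](C)CCOC=O | target

## Step count

- Total step count: 20.
- Longest linear sequence: 20 steps (1 → 29, steps 1–20); 16 steps from 6.

## Steps most likely to fail

**Step 5.** The SN2 event at C9 takes place next to quaternary C10. It may be slow enough for O-alkylation of the enolate or decay of the triflate to take over.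

The fallback makes the C9–C11 bond by aldol chemistry with a smaller and more reactive electrophile. It sets out from enolate 9 and alcohol 4. Dess–Martin oxidation of 4 gives (R)-3-methyl-5-oxopentyl pivalate F1. Enolate 9 adds to it at −78 °C to give the β-hydroxy ketone F2 (epimers at C9 and C11). Burgess dehydration gives the C9=C11 enone F3. A 1,4-reduction with [(Ph3P)CuH]6 spares the isolated vinyl group, and protonation from the open α face gives the C9 epimer of 10 F4. DBU then moves the chain away from the syn methyl of the bridge, and the route is rejoined at 10.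

**Step 7.** The C2 oxygen function may take part. Hemiketal formation with the C8 carbonyl could precede acetylation, or the C4 cation could be captured by the neighbouring acetate oxygen or by external acetate instead of losing a methyl proton.

The fallback changes the order of events and sets out from 10, whose only oxygen functions are the ketone and the pivalate. The same BF3·OEt2/Zn(OAc)2/Ac2O cleavage, which a vinyl group on the quaternary carbon is known to survive, gives the vinyl isopropenyl enol acetate F5. K2CO3 in MeOH gives the C9-equilibrated vinyl isopropenyl ketone F6. RhCl(PPh3)3-catalysed hydroboration with catecholborane prefers a monosubstituted alkene to a 1,1-disubstituted one and to a ketone, and it gives the C2 catechol boronate F7. Alkaline H2O2 then leads back to the route at 15.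

**Step 10.** The ene closure places the aluminium-bound oxygen syn-axial to C20. A stepwise Prins path may therefore intervene, with chloride capture at C4, proton loss toward endocyclic alkenes, or methyl transfer from aluminium to the aldehyde.

The fallback replaces the pericyclic closure by an allylmetal addition and sets out from 16. Ene-type allylic chlorination of the isopropenyl group (N-chlorosuccinimide, PhSeCl cat., CH2Cl2) gives the 2-(chloromethyl)allyl keto aldehyde F8. An intramolecular Nozaki–Hiyama allylation with CrCl2 in dilute THF is selective for the aldehyde over the ketone. It forms C2–C3 with allylic transposition, so the same exocyclic C4=CH2 results, and the route is rejoined at 17.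

## Further compounds

F1 | step 5 | (R)-3-methyl-5-oxopentyl pivalate | O=CC[C@H](C)CCOC(=O)C(C)(C)C
F2 | step 5 | 11-hydroxy aldol adduct of 9 and F1 (C9 and C11 epimers) | O=C1C(C(O)C[C@H](C)CCOC(=O)C(C)(C)C)[C@@](C)(C=C)[C@H]2C[C@@H]1C2(C)C
F3 | step 5 | C9=C11 alkylidene pinanone (E expected) | O=C1C(=CC[C@H](C)CCOC(=O)C(C)(C)C)[C@@](C)(C=C)[C@H]2C[C@@H]1C2(C)C
F4 | step 5 | C9 epimer of 10 (chain syn to the CMe2 bridge) | O=C1[C@H](CC[C@H](C)CCOC(=O)C(C)(C)C)[C@@](C)(C=C)[C@H]2C[C@@H]1C2(C)C
F5 | step 7 | 5-ethenyl-5-methyl-6-[(3S)-3-methyl-5-(pivaloyloxy)pentyl]-4-(prop-1-en-2-yl)cyclohex-1-en-1-yl acetate (9-epi series) | CC(=O)OC1=CC[C@@H](C(C)=C)[C@](C)(C=C)[C@@H]1CC[C@H](C)CCOC(=O)C(C)(C)C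
F6 | step 7 | 3-ethenyl-3-methyl-2-[(3S)-3-methyl-5-(pivaloyloxy)pentyl]-4-(prop-1-en-2-yl)cyclohexanone (natural C9) | O=C1CC[C@@H](C(C)=C)[C@](C)(C=C)[C@H]1CC[C@H](C)CCOC(=O)C(C)(C)C
F7 | step 7 | C2 catechol boronate of F6 | O=C1CC[C@@H](C(C)=C)[C@](C)(CCB2Oc3ccccc3O2)[C@H]1CC[C@H](C)CCOC(=O)C(C)(C)C
F8 | step 10 | allylic chloride of 16 (C5 bears a 3-chloroprop-1-en-2-yl group) | O=C1CC[C@@H](C(=C)CCl)[C@](C)(CC=O)[C@H]1CC[C@H](C)CCOC(=O)C(C)(C)C
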